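**Plan**

1. Ring A is the phenol ring (C1 OH, C2 OAr, C3 Br, C4 Br, C5 H, C6 Br) and ring B is the 2,4-dibromophenyl group. The target has no stereocentre.
2. Cuts, in order: C4–Br and C6–Br (para and ortho to the C1 hydroxyl), the O–CH3 bond of a C1 methyl ether, C2–C3 and C3–C4 together, and last the C2–O(ring B) bond.
3. Enabling feature: the C3 bromine is meta to the C1 oxygen and so closed to electrophilic bromination, but C3 lies between oxygen-bearing C2 and C4. Taken out as a CBr unit, it leaves a five-membered ring C1–C2=C4–C5–C6 whose C2=C4 bond is an aryl enol ether, a natural acceptor for dibromocarbene.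
4. Forward: ring B is bought. Cyclopentenone is epoxidised, 2,4-dibromophenoxide opens the epoxide at C2 and water is lost, C1 is ketalised, and CBr2 addition with cyclopropane opening enlarges the carbocycle from five to six atoms.
5. A dienone ketal flanked by a CH2 ionises to an O-alkylated arenium ion that sheds H+ long before water can add, so it gives an aryl ether and not a phenol. C1 is therefore carried as the dimethyl ketal, which ends as a methyl ether that BBr3 cleaves in the same flask, and Br2 then fills C4 and C6.
6. Stereochemistry: nothing to control. The transient stereocentres (epoxide, hydroxy ketone, cyclopropane, allylic bromide) are racemic and are erased before ring A becomes aromatic.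

Key step: step 4

Assumption: chiral intermediates are racemic, and their SMILES show one enantiomer only to convey relative configuration. The ring A labels C1–C6 of the target are used for the carbocycle at every stage, so C3 is absent before step 4.

**Step 1**
Reactants: 1 cyclopent-2-en-1-one
Product: 2 6-oxabicyclo[3.1.0]hexan-2-one (2,3-epoxycyclopentanone, racemic, cis-fused)
Conditions: 30% aq H2O2, NaOH (cat.), MeOH, 0 °C
Reagents that add atoms: hydrogen peroxide, OO
Why: Weitz–Scheffer nucleophilic epoxidation, in which hydroperoxide adds to the β-carbon (future C4) and the enolate closes on the O–O bond; the small bicycle allows only a cis fusion, and both racemic stereocentres vanish in step 2.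

**Step 2**
Reactants: 2 6-oxabicyclo[3.1.0]hexan-2-one, 3 2,4-dibromophenol
Product: 5 2-(2,4-dibromophenoxy)cyclopent-2-en-1-one, via trans-hydroxyketone 4 (not isolated)
Conditions: Cs2CO3 (20 mol %), DMF, 4 Å MS, 60 °C
Reagents that add atoms: none
Why: Opening of an α,β-epoxy ketone by a phenoxide at the carbonyl-activated α-carbon (SN2 with inversion, hence trans-4) followed by E1cB loss of the β-hydroxide is the established entry to 2-aryloxy enones, and the hydroxide released regenerates phenoxide, so base is needed only in catalytic amount.

**Step 3**
Reactants: 5 2-(2,4-dibromophenoxy)cyclopent-2-en-1-one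
Product: 6 2,4-dibromo-1-[(5,5-dimethoxycyclopent-1-en-1-yl)oxy]benzene
Conditions: MeOSiMe3 (3 equiv), Me3SiOTf (5 mol %), CH2Cl2, −78 °C; pyridine quench
Reagents that add atoms: methoxytrimethylsilane, CO[Si](C)(C)C
Why: Aprotic silyl-triflate acetalisation (Noyori conditions), in which the silyl triflate activates the carbonyl, two methoxysilane molecules deliver methoxide and irreversible disiloxane formation drives the reaction, while low temperature and the absence of protic acid keep the C2=C4 bond in place and suppress conjugate addition.

**Step 4**
Reactants: 6 2,4-dibromo-1-[(5,5-dimethoxycyclopent-1-en-1-yl)oxy]benzene, 7 bromoform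
Product: 10 2,4-dibromo-1-[(2-bromo-6,6-dimethoxycyclohexa-1,3-dien-1-yl)oxy]benzene, via dibromocyclopropane 8 (not isolated), via allylic bromide 9 (not isolated)
Conditions: CHBr3 (3 equiv), KOtBu (3.5 equiv), hexane, −20 → 0 °C; filter, concentrate; DBU (2 equiv), PhMe, 90 °C; short pad of basic alumina
Reagents that add atoms: bromoform, BrC(Br)Br
Why: Singlet dibromocarbene, released from bromoform by KOtBu through α-elimination, adds suprafacially in a concerted [2+1] cheletropic step to the C2=C4 enol ether of 6, bonding first at the unhindered and more nucleophilic C4, and so closes the three-membered ring of 8 while forming C3–C4 and C2–C3. On heating, 8 undergoes the two-electron disrotatory cyclopropyl-to-allyl opening; the five-membered ring permits only inward rotation of its tether, so the endo bromide leaves (Woodward–Hoffmann–DePuy rule), the shared C2–C4 bond breaks, and the six-membered ring arises by enlargement of the bicycle and not by an end-to-end cyclisation. The aryloxy-stabilised allyl cation recombines with bromide at the open C4 terminus to give 9, from which DBU removes a C5 proton (E2) to give 10. The closest known reactions are the dihalocarbene ring expansion of 1-alkoxycycloalkenes, which in hot amine bases ends in halo alkoxy dienes, and the thermal isomerisation of 6,6-dibromobicyclo[3.1.0]hexanes to 2,3-dibromocyclohexenes followed by dehydrobromination. Selectivity needed: only one alkene is present, proton loss can occur only at C5 because C1 is quaternary, the C2–O bond is kept because an O-aryl oxocarbenium ion cannot be dealkylated by bromide and no water or alcohol is present in the second stage, and the electron-poor aryloxy group together with the adjacent ketal delays ionisation of 8 until carbene generation is over, which protects the diene from a second addition. The two stereocentres of 8 (cis fusion imposed by the suprafacial addition, racemic) and the one of 9 disappear in achiral 10.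

**Step 5**
Reactants: 10 2,4-dibromo-1-[(2-bromo-6,6-dimethoxycyclohexa-1,3-dien-1-yl)oxy]benzene
Product: 12 3-bromo-2-(2,4-dibromophenoxy)phenol, via aryl methyl ether 11 (not isolated)
Conditions: BBr3 (3 equiv), CH2Cl2, −78 °C → rt; H2O
Reagents that add atoms: none
Why: Lewis-acid ionisation of the ketal gives the O-methyl arenium ion (the anisole protonated at C6), which loses the C6 proton at once to give 11 (aromatisation of a dienone ketal by loss of methanol), and the excess BBr3 then effects the standard aryl methyl ether cleavage, to which the diaryl ether and the C–Br bonds are inert.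

**Step 6**
Reactants: 12 3-bromo-2-(2,4-dibromophenoxy)phenol
Product: 13 3,4,6-tribromo-2-(2,4-dibromophenoxy)phenol (target)
Conditions: Br2 (2.05 equiv), AcOH, rt
Reagents that add atoms: bromine, BrBr
Why: Electrophilic aromatic bromination directed by the free C1 hydroxyl, whose only open ortho and para positions are C6 and C4; C5 is meta to it, and ring B, with one ether oxygen against two bromines, is far less reactive, so two equivalents should stop at the target.

**Compound list**

1 | cyclopent-2-en-1-one | O=C1C=CCC1 | starting material
2 | 6-oxabicyclo[3.1.0]hexan-2-one (racemic, cis-fused) | O=C1CC[C@H]2O[C@@H]12 | intermediate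
3 | 2,4-dibromophenol | Oc1ccc(Br)cc1Br | starting material
4 | trans-2-(2,4-dibromophenoxy)-3-hydroxycyclopentan-1-one (racemic, not isolated) | O=C1CC[C@@H](O)[C@@H]1Oc1ccc(Br)cc1Br | intermediate
5 | 2-(2,4-dibromophenoxy)cyclopent-2-en-1-one | O=C1CCC=C1Oc1ccc(Br)cc1Br | intermediate
6 | 2,4-dibromo-1-[(5,5-dimethoxycyclopent-1-en-1-yl)oxy]benzene | COC1(OC)CCC=C1Oc1ccc(Br)cc1Br | intermediate
7 | bromoform | BrC(Br)Br | starting material
8 | 6,6-dibromo-1-(2,4-dibromophenoxy)-2,2-dimethoxybicyclo[3.1.0]hexane (racemic, cis-fused, not isolated) | COC1(OC)CC[C@H]2C(Br)(Br)[C@@]12Oc1ccc(Br)cc1Br | intermediate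
9 | 2,4-dibromo-1-[(2,3-dibromo-6,6-dimethoxycyclohex-1-en-1-yl)oxy]benzene (racemic, one stereocentre, not isolated) | COC1(OC)CCC(Br)C(Br)=C1Oc1ccc(Br)cc1Br | intermediate
10 | 2,4-dibromo-1-[(2-bromo-6,6-dimethoxycyclohexa-1,3-dien-1-yl)oxy]benzene | COC1(OC)CC=CC(Br)=C1Oc1ccc(Br)cc1Br | intermediate
11 | 1-bromo-2-(2,4-dibromophenoxy)-3-methoxybenzene (not isolated) | COc1cccc(Br)c1Oc1ccc(Br)cc1Br | intermediate
12 | 3-bromo-2-(2,4-dibromophenoxy)phenol | Oc1cccc(Br)c1Oc1ccc(Br)cc1Br | intermediate
13 | 3,4,6-tribromo-2-(2,4-dibromophenoxy)phenol | Oc1c(Br)cc(Br)c(Br)c1Oc1ccc(Br)cc1Br | target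

Total step count: 6. Longest linear sequence: 6 steps (1 → 13).

**Steps most likely to fail**

**Step 4.**
- Carbene transfer may be sluggish, because the enol ether is deactivated by the electron-poor aryl group and by the neighbouring ketal.
- Ring opening may begin while carbene is still being generated, which exposes the diene to a second cyclopropanation.
- The allyl cation may be captured by a nucleophile at C2, with later loss of aryloxide.
- Premature loss of methanol from the diene is harmless, since it leads to the next intermediate 11.

The fallback gives up the ring expansion. It sets out from 3 and returns at 12. Nucleophilic aromatic substitution of purchased 3-bromo-2-fluorobenzaldehyde by 3 (K2CO3, DMAc, 120 °C; fluoride activated by the ortho formyl group) should give 3-bromo-2-(2,4-dibromophenoxy)benzaldehyde F1. Baeyer–Villiger oxidation (mCPBA, CH2Cl2), with migration of the oxygen-substituted aryl group, should give 3-bromo-2-(2,4-dibromophenoxy)phenyl formate F2. Methanolysis (K2CO3 cat., MeOH) then releases 12.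

**Step 3.**
- Methoxide may be delivered in the conjugate sense.
- The allylic ketal may transpose.
- The Lewis acid may ionise the product, with loss of methanol towards a cyclopentadiene.

The fallback installs the ketal before the C2–O bond. It sets out from 1 and returns at 6.
- Br2 in CH2Cl2 at 0 °C should give trans-2,3-dibromocyclopentan-1-one F3, from which Et3N in the same flask removes HBr to give 2-bromocyclopent-2-en-1-one F4.
- Protic ketalisation (HC(OMe)3, MeOH, p-toluenesulfonic acid cat.), in which the C2 bromine holds the double bond in place, gives 1-bromo-5,5-dimethoxycyclopent-1-ene F5.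
- Bromine–lithium exchange (n-BuLi, THF, −78 °C) gives (5,5-dimethoxycyclopent-1-en-1-yl)lithium F6.
- Trapping with 2-isopropoxy-4,4,5,5-tetramethyl-1,3,2-dioxaborolane gives 2-(5,5-dimethoxycyclopent-1-en-1-yl)-4,4,5,5-tetramethyl-1,3,2-dioxaborolane F7.
- Chan–Lam coupling of F7 with 3 (Cu(OAc)2, pyridine, 4 Å MS, air, CH2Cl2, rt) forms the C2–O bond and gives 6. Divalent copper at room temperature should leave the aryl bromides alone.

**Step 2.**
- Base-induced isomerisation or oligomerisation of the sensitive epoxy ketone may outrun attack by the weakly nucleophilic, ortho-hindered phenoxide.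
- The epoxide may open at the β-carbon in place of C2.

The fallback makes the C2–O bond by simple alkylation and introduces the double bond afterwards. It sets out from 3 and returns at 5. Alkylation of 3 with purchased 2-chlorocyclopentan-1-one (K2CO3, acetone, reflux) should give 2-(2,4-dibromophenoxy)cyclopentan-1-one F8. Silylation under equilibrating conditions (Me3SiCl, Et3N, DMF, 80 °C) favours the fully substituted enol ether {[2-(2,4-dibromophenoxy)cyclopent-1-en-1-yl]oxy}trimethylsilane F9. Metal-free dehydrogenation of this silyl enol ether (2-iodoxybenzoic acid, 4-methoxypyridine N-oxide, DMSO, rt) places the double bond between C2 and C4 and gives 5.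

**Further compounds**

F1 | step 4 | 3-bromo-2-(2,4-dibromophenoxy)benzaldehyde | O=Cc1cccc(Br)c1Oc1ccc(Br)cc1Br
F2 | step 4 | 3-bromo-2-(2,4-dibromophenoxy)phenyl formate | O=COc1cccc(Br)c1Oc1ccc(Br)cc1Br
F3 | step 3 | trans-2,3-dibromocyclopentan-1-one (racemic) | O=C1CC[C@@H](Br)[C@@H]1Br
F4 | step 3 | 2-bromocyclopent-2-en-1-one | O=C1CCC=C1Br
F5 | step 3 | 1-bromo-5,5-dimethoxycyclopent-1-ene | COC1(OC)CCC=C1Br
F6 | step 3 | (5,5-dimethoxycyclopent-1-en-1-yl)lithium | [Li]C1=CCCC1(OC)OC
F7 | step 3 | 2-(5,5-dimethoxycyclopent-1-en-1-yl)-4,4,5,5-tetramethyl-1,3,2-dioxaborolane | COC1(OC)CCC=C1B1OC(C)(C)C(C)(C)O1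
F8 | step 2 | 2-(2,4-dibromophenoxy)cyclopentan-1-one (racemic) | O=C1CCCC1Oc1ccc(Br)cc1Br
F9 | step 2 | {[2-(2,4-dibromophenoxy)cyclopent-1-en-1-yl]oxy}trimethylsilane | C[Si](C)(C)OC1=C(Oc2ccc(Br)cc2Br)CCC1
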